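Chromene numbering of the target is used throughout: O1, C2, C3, C4, C4a, C5 (OMe), C6 (dione), C7 (OH), C8 (prenyl), C8a.

**Plan**

1. Retrosynthesis: ring C (the pyran) is cut first at C3=C4 and O1–C2, leaving salicylaldehyde 18 and the C4 unit 19. Then the two aryl–CO bonds of the dione are cut (two aryllithiums plus the C2O2 donor 11), then formyl–C4a, then prenyl–C8, down to 5-methoxyresorcinol 1.
2. Forward: ring A is bought, and its three CH positions are filled in turn by directed ortho-lithiation (prenyl between the two OMOM groups, then CHO, then the dione that brings ring B). Mirror-symmetric 6 removes every regiochemical choice, and ring C closes last on the unprotected molecule.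
3. Enabling feature: in 18 the formyl carbon on C4a has the C5 methoxy group on one side and its only free neighbouring hydroxyl (on C8a) on the other. This is a salicylaldehyde unit set in the electron-rich phloroglucinol ring A. Boron can be bound there and deliver its alkenyl group, the amine can be pushed out to an ortho-quinone methide, and the oxatriene O=C8a–C4a=C4–C3=C2 can close.
4. Helpers: MOM ethers serve as directing and protecting groups, and an imidazolidine serves as a temporary ring on the aldehyde. One acid step removes all of them before the key event.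
5. Stereochemistry: the target has no stereocentre. C3=C4 is cis by ring membership, and both alkene termini bearing methyl groups carry two of them.

Key step: step 7

Assumption: 1, 4, 11, 12 and 19 are taken as purchasable, and the 2-hydroxybenzils 18 and 23 are treated in their open dione form.

**Step 1**
Reactants: 1 5-methoxyresorcinol
Product: 3 1-methoxy-3,5-bis(methoxymethoxy)benzene, via disodium bis-phenoxide 2 (not isolated)
Conditions: NaH (2.4 equiv), MOMCl (2.4 equiv), DMF, 0 °C to rt
Reagents that add atoms: chloromethyl methyl ether (MOMCl), COCCl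
Why: Williamson-type O-alkylation of bis-phenoxide 2 with the reactive chloromethyl ether should protect both hydroxyls and install the two strongest ortho-directing groups for the later lithiations.

**Step 2**
Reactants: 3 1-methoxy-3,5-bis(methoxymethoxy)benzene; 4 prenyl bromide (1-bromo-3-methylbut-2-ene)
Product: 6 5-methoxy-1,3-bis(methoxymethoxy)-2-(3-methylbut-2-en-1-yl)benzene, via aryllithium 5 (not isolated)
Conditions: n-BuLi (1.1 equiv), THF, 0 °C; then 4, −78 °C to rt
Reagents that add atoms: none
Why: Directed ortho-metalation should occur at the CH flanked by the two coordinating OMOM groups, which outrank OMe as directors, and aryllithium 5 is then alkylated by the primary allylic bromide in an SN2 reaction to give mirror-symmetric 6.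

**Step 3**
Reactants: 6 5-methoxy-1,3-bis(methoxymethoxy)-2-(3-methylbut-2-en-1-yl)benzene
Product: 9 6-methoxy-2,4-bis(methoxymethoxy)-3-(3-methylbut-2-en-1-yl)benzaldehyde, via aryllithium 7 (not isolated), via lithium hemiaminal alkoxide 8 (not isolated)
Conditions: n-BuLi (1.15 equiv), THF, 0 °C; DMF, 0 °C to rt; aq NH4Cl
Reagents that add atoms: N,N-dimethylformamide (DMF), CN(C)C=O
Why: A second directed ortho-metalation can only strike one of the two equivalent CH positions between OMe and OMOM, and formylation of 7 with DMF rests at tetrahedral adduct 8 until the quench, so a single aldehyde should result.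

**Step 4**
Reactants: 9 6-methoxy-2,4-bis(methoxymethoxy)-3-(3-methylbut-2-en-1-yl)benzaldehyde
Product: 10 2-[6-methoxy-2,4-bis(methoxymethoxy)-3-(3-methylbut-2-en-1-yl)phenyl]-1,3-dimethylimidazolidine
Conditions: MeNHCH2CH2NHMe (1.5 equiv), 4 Å molecular sieves, toluene, 80 °C
Reagents that add atoms: N,N'-dimethylethylenediamine, CNCCNC
Why: Condensation of an aldehyde with a 1,2-bis(secondary amine) to a cyclic aminal needs no acid, so the MOM ethers are safe, and the imidazolidine ring is inert to n-BuLi.

**Step 5**
Reactants: 10 2-[6-methoxy-2,4-bis(methoxymethoxy)-3-(3-methylbut-2-en-1-yl)phenyl]-1,3-dimethylimidazolidine; 11 1,4-dimethylpiperazine-2,3-dione; 12 1-bromo-4-(methoxymethoxy)benzene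
Product: 17 1-[3-(1,3-dimethylimidazolidin-2-yl)-2-methoxy-4,6-bis(methoxymethoxy)-5-(3-methylbut-2-en-1-yl)phenyl]-2-[4-(methoxymethoxy)phenyl]ethane-1,2-dione, via ring A aryllithium 13 (not isolated), via mono-adduct 14 (not isolated), via ring B aryllithium 15 (not isolated), via bis-adduct 16 (not isolated)
Conditions: 10, n-BuLi (1.05 equiv), THF, 0 °C; 11 (1.0 equiv), −78 to 0 °C; then 15 (from 12, n-BuLi, THF, −78 °C; 1.2 equiv), −78 °C to rt; aq NH4Cl
Reagents that add atoms: none
Why: A third directed ortho-metalation at the last ring A CH gives 13, whose addition to cyclic oxamide 11 stops at the stable lithium hemiaminal 14 because a second hindered aryl cannot enter, the unhindered 15 from bromine–lithium exchange then takes the remaining amide carbonyl, and the buffered quench collapses 16 to the unsymmetrical benzil (sequential organolithium addition to a piperazine-2,3-dione, a known 1,2-dione synthesis).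

**Step 6**
Reactants: 17 1-[3-(1,3-dimethylimidazolidin-2-yl)-2-methoxy-4,6-bis(methoxymethoxy)-5-(3-methylbut-2-en-1-yl)phenyl]-2-[4-(methoxymethoxy)phenyl]ethane-1,2-dione
Product: 18 2,4-dihydroxy-5-[2-(4-hydroxyphenyl)-2-oxoacetyl]-6-methoxy-3-(3-methylbut-2-en-1-yl)benzaldehyde
Conditions: 3 M aq HCl, THF, 40 °C
Reagents that add atoms: water, O
Why: Acid-catalysed aminal and acetal hydrolysis should release the aldehyde at once and the three phenols next, the two ring A MOM ethers being accelerated by their neighbouring carbonyl groups, under the dilute aqueous conditions commonly used for prenylated phenols.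

**Step 7**
Reactants: 18 2,4-dihydroxy-5-[2-(4-hydroxyphenyl)-2-oxoacetyl]-6-methoxy-3-(3-methylbut-2-en-1-yl)benzaldehyde; 19 (2-methylprop-1-en-1-yl)boronic acid
Product: 23 derrisdione A, via iminium boronate 20 (not isolated), via allylic amine 21 (not isolated), via ortho-quinone methide 22 (not isolated)
Conditions: 19 (2.5 equiv), Bn2NH (0.5 equiv), 1,4-dioxane, 90 °C, Ar
Reagents that add atoms: none
Why: Dibenzylamine condenses with the formyl group of 18 while the C8a phenoxide binds 19, and zwitterion 20 passes its 2-methylprop-1-enyl group from boron to the iminium carbon within the complex (Petasis borono-Mannich reaction), which makes the C4–C3 bond in racemic amine 21. At 90 °C the electron-rich ring A pushes the amine out of 21, so that the amine returns to the cycle, and the resulting vinylogous ortho-quinone methide 22 closes its 1-oxatriene (O=C8a–C4a=C4–C3=C2) by a thermal oxa-6π electrocyclisation, which forms O1–C2, closes the six-membered ring C and restores the aromaticity of ring A. The closest known reaction type is the amine-catalysed condensation of salicylaldehydes with alkenylboronic acids to 2H-chromenes. No stereocentre has to be controlled, since the carbinamine centre of 21 is erased in 22, C2 carries two methyl groups and C3=C4 can only be cis inside the ring. The site selectivity between the two ring A hydroxyls is secured by the substrate, because the formyl carbon has only the C8a hydroxyl as free neighbour (C5 carries OMe), whereas the C7 hydroxyl lies between the prenyl group and the C6 ketone, to which it is hydrogen-bonded. The chemoselectivity over the 1,2-dione follows from the fact that a secondary amine gives an iminium ion only with the aldehyde and that transfer needs the boron-bound phenoxide next to it, and the prenyl alkene is safe because neither acid nor oxidant is present.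

**Compound list**

1 | 5-methoxyresorcinol | COc1cc(O)cc(O)c1 | starting material
2 | disodium 5-methoxybenzene-1,3-diolate (not isolated) | COc1cc([O-])cc([O-])c1.[Na+].[Na+] | intermediate
3 | 1-methoxy-3,5-bis(methoxymethoxy)benzene | COCOc1cc(OC)cc(OCOC)c1 | intermediate
4 | prenyl bromide | CC(C)=CCBr | starting material
5 | [4-methoxy-2,6-bis(methoxymethoxy)phenyl]lithium (not isolated) | [Li]c1c(OCOC)cc(OC)cc1OCOC | intermediate
6 | 5-methoxy-1,3-bis(methoxymethoxy)-2-(3-methylbut-2-en-1-yl)benzene | COCOc1cc(OC)cc(OCOC)c1CC=C(C)C | intermediate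
7 | [6-methoxy-2,4-bis(methoxymethoxy)-3-(3-methylbut-2-en-1-yl)phenyl]lithium (not isolated) | [Li]c1c(OC)cc(OCOC)c(CC=C(C)C)c1OCOC | intermediate
8 | lithium (dimethylamino)(aryl)methoxide from 7 and DMF, racemic (not isolated) | [Li]OC(N(C)C)c1c(OC)cc(OCOC)c(CC=C(C)C)c1OCOC | intermediate
9 | 6-methoxy-2,4-bis(methoxymethoxy)-3-(3-methylbut-2-en-1-yl)benzaldehyde | O=Cc1c(OC)cc(OCOC)c(CC=C(C)C)c1OCOC | intermediate
10 | 2-[6-methoxy-2,4-bis(methoxymethoxy)-3-(3-methylbut-2-en-1-yl)phenyl]-1,3-dimethylimidazolidine | CN1CCN(C)C1c1c(OC)cc(OCOC)c(CC=C(C)C)c1OCOC | intermediate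
11 | 1,4-dimethylpiperazine-2,3-dione | CN1CCN(C)C(=O)C1=O | starting material
12 | 1-bromo-4-(methoxymethoxy)benzene | COCOc1ccc(Br)cc1 | starting material
13 | ring A aryllithium from 10 (not isolated) | CN1CCN(C)C1c1c(OC)c([Li])c(OCOC)c(CC=C(C)C)c1OCOC | intermediate
14 | lithium alkoxide mono-adduct of 13 to 11, racemic (not isolated) | CN1CCN(C)C(O[Li])(c2c(OC)c(C3N(C)CCN3C)c(OCOC)c(CC=C(C)C)c2OCOC)C1=O | intermediate
15 | [4-(methoxymethoxy)phenyl]lithium (not isolated) | [Li]c1ccc(OCOC)cc1 | intermediate
16 | dilithium bis-adduct of 13 and 15 to 11, mixture of diastereomers (not isolated) | CN1CCN(C)C(O[Li])(c2c(OC)c(C3N(C)CCN3C)c(OCOC)c(CC=C(C)C)c2OCOC)C1(O[Li])c1ccc(OCOC)cc1 | intermediate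
17 | 1-[3-(1,3-dimethylimidazolidin-2-yl)-2-methoxy-4,6-bis(methoxymethoxy)-5-(3-methylbut-2-en-1-yl)phenyl]-2-[4-(methoxymethoxy)phenyl]ethane-1,2-dione | COCOc1ccc(cc1)C(=O)C(=O)c1c(OC)c(C2N(C)CCN2C)c(OCOC)c(CC=C(C)C)c1OCOC | intermediate
18 | 2,4-dihydroxy-5-[2-(4-hydroxyphenyl)-2-oxoacetyl]-6-methoxy-3-(3-methylbut-2-en-1-yl)benzaldehyde | COc1c(C=O)c(O)c(CC=C(C)C)c(O)c1C(=O)C(=O)c1ccc(O)cc1 | intermediate
19 | (2-methylprop-1-en-1-yl)boronic acid | CC(C)=CB(O)O | starting material
20 | dibenzyliminium aryloxyboronate zwitterion (not isolated) | COc1c(C=[N+](Cc2ccccc2)Cc2ccccc2)c(O[B-](O)(O)C=C(C)C)c(CC=C(C)C)c(O)c1C(=O)C(=O)c1ccc(O)cc1 | intermediate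
21 | 2-[1-(dibenzylamino)-3-methylbut-2-en-1-yl]phenol form of 18, racemic (not isolated) | COc1c(C(C=C(C)C)N(Cc2ccccc2)Cc2ccccc2)c(O)c(CC=C(C)C)c(O)c1C(=O)C(=O)c1ccc(O)cc1 | intermediate
22 | vinylogous ortho-quinone methide, exocyclic alkene geometry not fixed (not isolated) | COC1=C(C(=O)C(=O)c2ccc(O)cc2)C(O)=C(CC=C(C)C)C(=O)C1=CC=C(C)C | intermediate
23 | derrisdione A | COc1c2c(c(CC=C(C)C)c(O)c1C(=O)C(=O)c1ccc(O)cc1)OC(C)(C)C=C2 | target

**Total step count:** 7. **Longest linear sequence:** 7 steps (1 to 23).

**Steps most likely to fail**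

**Step 7.** Iminium formation and alkenyl transfer may be slow at an aldehyde that is flanked on both sides and fed by three oxygen donors. Protodeboronation of 19 and capture of boron by the 2-hydroxyketone chelate could then win.

Fallback (sets out from 9, comes back at 23): the pyran ring is built early, with a carbanion in place of the boronate. 2-Methylprop-1-enylmagnesium bromide is added to 9 (THF, 0 °C) to give the racemic allylic benzylic alcohol F1. Dilute HCl in THF removes both MOM groups and ionises the alcohol, and the same kind of oxatriene closes to 5-methoxy-2,2-dimethyl-8-prenyl-2H-chromen-7-ol F2. NaH and MOMCl give the MOM ether F3. n-BuLi lithiates the only aromatic CH (C6, between OMe and OMOM) to the aryllithium F4. This is passed through the relay of step 5 with 11 and 15, by way of the mono-adduct F5 and the bis-adduct F6, to bis-MOM derrisdione A F7. Dilute HCl in THF then frees 23.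

**Step 5.** Addition of the doubly ortho-substituted aryllithium to the poorly soluble oxamide may be sluggish. Statistical scrambling of the two aryl groups over the two carbonyls may erode the cross-selectivity.

Fallback (sets out from 10, comes back at 17): the dione is reached through the benzoin oxidation level. Aryllithium 13, made from 10 as before, is trapped by the unhindered and far more electrophilic formyl group of anhydrous [4-(methoxymethoxy)phenyl]glyoxal F8. This reagent is made by SeO2 oxidation of purchased 1-[4-(methoxymethoxy)phenyl]ethanone followed by azeotropic drying. The addition gives the racemic benzoin F9, and a Swern oxidation converts it to 17.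

**Step 6.** Acid-catalysed addition of a freed phenol to the prenyl alkene (closure to a chroman) may set in before the last MOM ether has gone.

Fallback (sets out from 17, comes back at 18): proton-driven hydrolysis of the ethers is replaced by silyl transfer in a buffered medium, so that free phenols and strong acid never meet. The aminal alone is opened with cold dilute oxalic acid in wet THF to give the tris-MOM aldehyde F10. TMSOTf and 2,2'-bipyridyl in MeCN exchange the three MOM groups for silyl groups to give the tris(trimethylsilyl) ether F11. Addition of water hydrolyses this to 18.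

**Further compounds**

F1 | step 7 | 1-[6-methoxy-2,4-bis(methoxymethoxy)-3-(3-methylbut-2-en-1-yl)phenyl]-3-methylbut-2-en-1-ol (racemic) | COc1cc(OCOC)c(CC=C(C)C)c(OCOC)c1C(O)C=C(C)C
F2 | step 7 | 5-methoxy-2,2-dimethyl-8-(3-methylbut-2-en-1-yl)-2H-chromen-7-ol | COc1cc(O)c(CC=C(C)C)c2OC(C)(C)C=Cc12
F3 | step 7 | 5-methoxy-7-(methoxymethoxy)-2,2-dimethyl-8-(3-methylbut-2-en-1-yl)-2H-chromene | COc1cc(OCOC)c(CC=C(C)C)c2OC(C)(C)C=Cc12
F4 | step 7 | 6-lithio derivative of F3 | COc1c([Li])c(OCOC)c(CC=C(C)C)c2OC(C)(C)C=Cc12
F5 | step 7 | lithium alkoxide mono-adduct of F4 to 11 (racemic) | CN1CCN(C)C(O[Li])(c2c(OC)c3C=CC(C)(C)Oc3c(CC=C(C)C)c2OCOC)C1=O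
F6 | step 7 | dilithium bis-adduct of F4 and 15 to 11 (mixture of diastereomers) | CN1CCN(C)C(O[Li])(c2c(OC)c3C=CC(C)(C)Oc3c(CC=C(C)C)c2OCOC)C1(O[Li])c1ccc(OCOC)cc1
F7 | step 7 | bis(methoxymethyl) ether of derrisdione A | COCOc1ccc(cc1)C(=O)C(=O)c1c(OC)c2C=CC(C)(C)Oc2c(CC=C(C)C)c1OCOC
F8 | step 5 | 2-[4-(methoxymethoxy)phenyl]-2-oxoacetaldehyde | COCOc1ccc(cc1)C(=O)C=O
F9 | step 5 | 2-[3-(1,3-dimethylimidazolidin-2-yl)-2-methoxy-4,6-bis(methoxymethoxy)-5-(3-methylbut-2-en-1-yl)phenyl]-2-hydroxy-1-[4-(methoxymethoxy)phenyl]ethanone (racemic) | COCOc1ccc(cc1)C(=O)C(O)c1c(OC)c(C2N(C)CCN2C)c(OCOC)c(CC=C(C)C)c1OCOC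
F10 | step 6 | 6-methoxy-2,4-bis(methoxymethoxy)-5-{2-[4-(methoxymethoxy)phenyl]-2-oxoacetyl}-3-(3-methylbut-2-en-1-yl)benzaldehyde | COCOc1ccc(cc1)C(=O)C(=O)c1c(OC)c(C=O)c(OCOC)c(CC=C(C)C)c1OCOC
F11 | step 6 | tris(trimethylsilyl) ether of 18 | C[Si](C)(C)Oc1ccc(cc1)C(=O)C(=O)c1c(OC)c(C=O)c(O[Si](C)(C)C)c(CC=C(C)C)c1O[Si](C)(C)C
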